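Locants used below: seven-membered ring C1(CH3)=C2–C3(O-isovaleryl)–C4(CH3, fusion)–C5(H, fusion)–C6(O-aroyl)–C7; five-membered ring C4–C8–C9–C10(OH, i-Pr)–C5.
Retrosynthesis: esters off; C10–OH/i-Pr back to a C10 ketone (via the epoxide of a C9=C10 alkene); C4–CH3 back to a C3=C4 silyl enol ether; C1–CH3 back to an ester carbon; the bicycle is then cut at C1–C2 and C5–C6.
Enabling feature: the cycloheptene is a masked cyclohepta-1,4-diene. C6–C7–C1 (CH–O, CH2, C–CH3) is a three-carbon vinylcarbenoid, and C2–C3–C4–C5 (oxygen on C3, quaternary C4) is a 2-silyloxy-1,3-diene, so one (4+3) event makes both bonds.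
Forward: the cyclopentene is bought and the seven-membered ring is annulated onto it (step 6); then C1 ester to CH3, C4 methylation, enone, C10 elaboration, reductions and the two esterifications.
Stereochemistry: C5/C6 from the chiral dirhodium catalyst and the boat Cope transition state; C4 by enolate methylation syn to H5 (cis fusion); C10 by convex-face epoxidation and hydride opening; C3 by convex-face hydride delivery.

Key step: step 6

Remark: 3-bromocyclopent-2-en-1-one, ethyl diazoacetate, [(tert-butyldimethylsilyl)oxy]acetaldehyde and all reagents named are taken as purchasable.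
Remark: the sense of induction of Rh2(S-DOSP)4 is assigned by analogy with its cyclopropanations of electron-rich alkenes; Rh2(R-DOSP)4 is used should the enantiomeric series arise.

Step 1
Reactants: 1 3-bromocyclopent-2-en-1-one
Product: 2 7-bromo-1,4-dioxaspiro[4.4]non-6-ene
Conditions: TMSOCH2CH2OTMS, TMSOTf (cat.), CH2Cl2, −78 to −20 °C
Reagents that add atoms: 1,2-bis(trimethylsilyloxy)ethane, C[Si](C)(C)OCCO[Si](C)(C)C
Why: Aprotic TMSOTf-catalysed ketalisation with the bis-silyl ether should protect the enone carbonyl without double-bond migration or displacement of the vinylic bromide.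

Step 2
Reactants: 2 7-bromo-1,4-dioxaspiro[4.4]non-6-ene
Product: 4 1-(1,4-dioxaspiro[4.4]non-6-en-7-yl)ethan-1-one, via vinyllithium 3 (not isolated)
Conditions: t-BuLi (2.1 equiv), Et2O, −78 °C; MeC(O)N(OMe)Me, −78 to 0 °C; aq. NH4Cl
Reagents that add atoms: N-methoxy-N-methylacetamide, CON(C)C(C)=O
Why: Bromine–lithium exchange followed by acylation with the N-methoxy-N-methyl amide should stop at the methyl ketone because the chelated tetrahedral adduct survives until work-up.

Step 3
Reactants: 4 1-(1,4-dioxaspiro[4.4]non-6-en-7-yl)ethan-1-one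
Product: 5 tert-butyl{[1-(1,4-dioxaspiro[4.4]non-6-en-7-yl)ethenyl]oxy}dimethylsilane
Conditions: TBSOTf, Et3N, CH2Cl2, −78 to 0 °C
Reagents that add atoms: tert-butyldimethylsilyl trifluoromethanesulfonate, CC(C)(C)[Si](C)(C)OS(=O)(=O)C(F)(F)F
Why: Soft enolisation (silyl triflate/amine) can only remove a proton from the acetyl methyl group and should give the cross-conjugated 2-silyloxy-1,3-diene.

Step 4
Reactants: 6 ethyl diazoacetate; 7 [(tert-butyldimethylsilyl)oxy]acetaldehyde
Product: 8 ethyl 4-[(tert-butyldimethylsilyl)oxy]-2-diazo-3-hydroxybutanoate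
Conditions: DBU (cat.), MeCN, 23 °C
Reagents that add atoms: none
Why: Base-catalysed aldol-type addition of the diazoacetate carbon to the aldehyde gives the β-hydroxy-α-diazo ester, whose racemic carbinol centre is removed in the next step.

Step 5
Reactants: 8 ethyl 4-[(tert-butyldimethylsilyl)oxy]-2-diazo-3-hydroxybutanoate
Product: 10 ethyl (3E)-4-[(tert-butyldimethylsilyl)oxy]-2-diazobut-3-enoate, via dichlorophosphate 9 (not isolated)
Conditions: POCl3, Et3N, CH2Cl2, 0 °C
Reagents that add atoms: none
Why: Phosphorylation of the carbinol and anti-periplanar E2 elimination is the standard dehydration route to vinyldiazoacetates and should give the conjugated E isomer.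

Step 6
Reactants: 5 tert-butyl{[1-(1,4-dioxaspiro[4.4]non-6-en-7-yl)ethenyl]oxy}dimethylsilane; 10 ethyl (3E)-4-[(tert-butyldimethylsilyl)oxy]-2-diazobut-3-enoate
Product: 12 bicyclic cycloheptadiene ester (C1–CO2Et; C1=C7; C3=C4 silyl enol ether; C6–OTBS; C10 ketal; H5/H6 cis), via divinylcyclopropane 11 (not isolated)
Conditions: Rh2(S-DOSP)4 (dirhodium tetrakis[(S)-N-(4-dodecylbenzenesulfonyl)prolinate], 1 mol%), 2,2-dimethylbutane, −40 °C, slow addition of 10; then 23 to 50 °C
Reagents that add atoms: none
Why: The dirhodium catalyst converts 10 into a donor/acceptor rhodium vinylcarbenoid that cyclopropanates the electron-rich C2=C3 silyl enol ether alkene of 5 with the two alkenyl groups cis (11), and 11 then undergoes a [3,3] divinylcyclopropane Cope shift through the boat transition state, forming C5–C6 as the cyclopropane bond C1–C3 breaks and leaving C1–C2 as the second new ring bond. The closest known reaction type is the tandem cyclopropanation/Cope rearrangement of vinyldiazoacetates with 2-silyloxy dienes, a formal [4+3] cycloaddition. The seven-membered ring is closed as a (4+3) annulation onto the existing cyclopentene, its last bond by a concerted suprafacial sigmatropic ring expansion of the three-membered ring. The absolute configuration at C5 and C6 follows from the face of C2=C3 that the chiral catalyst selects, and their relative configuration (H5 and H6 cis, OTBS on the side of C10) from the boat geometry combined with the E geometry of the silyloxyvinyl group and the ring-fixed geometry of C4=C5. The step needs site selectivity for C2=C3 over the trisubstituted C4=C5 alkene and reaction at the carbenoid carbon instead of the vinylogous position; the 1,1-disubstituted silyl enol ether, the substituent on the vinyl terminus of 10 and the hydrocarbon solvent should secure both, and the achiral diene leaves the catalyst as the only source of asymmetry.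

Step 7
Reactants: 12 bicyclic cycloheptadiene ester
Product: 13 allylic alcohol (C1–CH2OH)
Conditions: DIBAL-H (i-Bu2AlH, 2.5 equiv), CH2Cl2, −78 °C; aq. KNaC4H4O6
Reagents that add atoms: none
Why: 1,2-Reduction of the conjugated ester by the aluminium hydride gives the primary allylic alcohol while silyl enol ether, silyl ether and ketal are inert.

Step 8
Reactants: 13 allylic alcohol (C1–CH2OH)
Product: 16 exo-methylene silyl enol ether (C1=CH2; C7H2), via sulfonylhydrazine 14 (not isolated), via allylic diazene 15 (not isolated)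
Conditions: PPh3, DEAD, 2-nitrobenzenesulfonohydrazide, N-methylmorpholine, −30 to 23 °C
Reagents that add atoms: none
Why: Mitsunobu N-alkylation of the sulfonohydrazide, loss of sulfinic acid and retro-ene loss of N2 from the monoalkyl diazene (reductive 1,3-transposition of an allylic alcohol) deliver hydrogen to C7 and leave the former ester carbon as the exocyclic methylene on C1.

Step 9
Reactants: 16 exo-methylene silyl enol ether
Product: 18 enone ketal (C1(CH3)=C2–C3=O; C4–CH3; cis-fused), via methyl ketone 17 (not isolated)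
Conditions: TASF ([(Me2N)3S][Me3SiF2]), MeI, THF, −78 to 0 °C; evaporate; then DBU, CH2Cl2, 23 °C
Reagents that add atoms: iodomethane, CI
Why: Fluoride unmasks the regiodefined C3–C4 enolate, which should be C-methylated at C4 on the face of H5 (the C6 and C10 ring bonds lean to the other face) to set the quaternary centre with cis fusion (regiospecific enolate alkylation), after which DBU moves the β,γ-exocyclic alkene into conjugation as C1=C2.

Step 10
Reactants: 18 enone ketal
Product: 19 enone ketone (C3 enone; C10 ketone; C6–OTBS)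
Conditions: PPTS, acetone/H2O, 50 °C
Reagents that add atoms: water, O
Why: Mild acid-catalysed ketal hydrolysis frees the C10 ketone while the secondary silyl ether and the enone should survive.

Step 11
Reactants: 19 enone ketone
Product: 21 enol triflate (C9=C10–OTf), via lithium enolate 20 (not isolated)
Conditions: LiHMDS (LiN(SiMe3)2), THF, −78 °C; N-(5-chloropyridin-2-yl)bis(trifluoromethanesulfonyl)imide, −78 to 0 °C
Reagents that add atoms: N-(5-chloropyridin-2-yl)bis(trifluoromethanesulfonyl)imide, O=S(=O)(N(c1ccc(Cl)cn1)S(=O)(=O)C(F)(F)F)C(F)(F)F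
Why: Kinetic deprotonation at the unhindered C9 methylene (not the hindered C5 methine or the enone γ-positions) and O-triflation of the enolate give the C9=C10 enol triflate.

Step 12
Reactants: 21 enol triflate
Product: 22 isopropyl cyclopentene enone (C9=C10–i-Pr)
Conditions: i-PrZnBr, Pd(OAc)2, CPhos, THF, 23 °C
Reagents that add atoms: isopropylzinc bromide, CC(C)[Zn]Br
Why: Negishi coupling of the alkenyl triflate with the secondary alkylzinc reagent (the biarylphosphine suppresses β-hydride isomerisation) installs the isopropyl group without touching the enone.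

Step 13
Reactants: 22 isopropyl cyclopentene enone
Product: 23 epoxy enone (C9–C10 epoxide; oxygen on the face of H5 and the C4 methyl)
Conditions: mCPBA, NaHCO3, CH2Cl2, 0 °C
Reagents that add atoms: 3-chloroperoxybenzoic acid, OOC(=O)c1cccc(Cl)c1
Why: Peracid epoxidation is chemoselective for the electron-rich trisubstituted cyclopentene over the enone and should occur on the convex face, anti to the C5–C6 bond, which sets the C10–O configuration.

Step 14
Reactants: 23 epoxy enone
Product: 24 diol (C3–OH; C10–OH; C6–OTBS)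
Conditions: LiAlH4, THF, −78 to 23 °C
Reagents that add atoms: none
Why: Hydride opens the epoxide by SN2 attack at the secondary C9 (C10–O bond untouched, giving the tertiary alcohol with retention) and reduces the enone 1,2 from the convex face to give the C3 alcohol trans to the C4 methyl.

Step 15
Reactants: 24 diol
Product: 25 C3 isovalerate (C10–OH free; C6–OTBS)
Conditions: 3-methylbutanoyl chloride, pyridine, DMAP (cat.), CH2Cl2, 0 to 23 °C
Reagents that add atoms: 3-methylbutanoyl chloride, CC(C)CC(Cl)=O
Why: DMAP-catalysed acylation takes the secondary allylic C3 alcohol while the tertiary C10 alcohol should not react.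

Step 16
Reactants: 25 C3 isovalerate
Product: 26 C6 alcohol (C3 isovalerate; C10–OH)
Conditions: HF·pyridine, pyridine, THF, 0 to 23 °C
Reagents that add atoms: none
Why: Buffered fluoride desilylation cleaves the secondary silyl ether under conditions too weakly basic for acyl migration from O3 to O6.

Step 17
Reactants: 26 C6 alcohol
Product: 27 C6 4-acetoxybenzoate
Conditions: 4-acetoxybenzoyl chloride, Et3N, DMAP (cat.), CH2Cl2, 23 °C
Reagents that add atoms: 4-acetoxybenzoyl chloride, CC(=O)Oc1ccc(cc1)C(Cl)=O
Why: Nucleophile-catalysed acylation of the only remaining secondary alcohol installs the aroyl ester with the phenol carried as its acetate.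

Step 18
Reactants: 27 C6 4-acetoxybenzoate
Product: 28 target diester (CNP0086724.3)
Conditions: NH3 (MeOH), 0 °C
Reagents that add atoms: none
Why: Ammonolysis is selective for the activated aryl acetate over the two alkyl carboxylate esters.

Compound list
1 | 3-bromocyclopent-2-en-1-one | O=C1CCC(Br)=C1 | starting material
2 | 7-bromo-1,4-dioxaspiro[4.4]non-6-ene | BrC1=CC2(CC1)OCCO2 | intermediate
3 | (1,4-dioxaspiro[4.4]non-6-en-7-yl)lithium (vinyllithium) | [Li]C1=CC2(CC1)OCCO2 | intermediate
4 | 1-(1,4-dioxaspiro[4.4]non-6-en-7-yl)ethan-1-one | CC(=O)C1=CC2(CC1)OCCO2 | intermediate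
5 | tert-butyl{[1-(1,4-dioxaspiro[4.4]non-6-en-7-yl)ethenyl]oxy}dimethylsilane (2-silyloxy diene) | C=C(O[Si](C)(C)C(C)(C)C)C1=CC2(CC1)OCCO2 | intermediate
6 | ethyl diazoacetate | CCOC(=O)C=[N+]=[N-] | starting material
7 | [(tert-butyldimethylsilyl)oxy]acetaldehyde | CC(C)(C)[Si](C)(C)OCC=O | starting material
8 | ethyl 4-[(tert-butyldimethylsilyl)oxy]-2-diazo-3-hydroxybutanoate (racemic) | CCOC(=O)C(=[N+]=[N-])C(O)CO[Si](C)(C)C(C)(C)C | intermediate
9 | dichlorophosphate of 8 | CCOC(=O)C(=[N+]=[N-])C(OP(=O)(Cl)Cl)CO[Si](C)(C)C(C)(C)C | intermediate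
10 | ethyl (3E)-4-[(tert-butyldimethylsilyl)oxy]-2-diazobut-3-enoate | CCOC(=O)C(=[N+]=[N-])/C=C/O[Si](C)(C)C(C)(C)C | intermediate
11 | cis-divinylcyclopropane: ethyl 1-[(E)-2-(TBS-oxy)ethenyl]-2-(TBS-oxy)-2-(1,4-dioxaspiro[4.4]non-6-en-7-yl)cyclopropane-1-carboxylate, alkenyl groups cis | CCOC(=O)[C@]1(/C=C/O[Si](C)(C)C(C)(C)C)C[C@@]1(O[Si](C)(C)C(C)(C)C)C2=CC3(CC2)OCCO3 | intermediate
12 | bicyclic cycloheptadiene ester: C1–CO2Et, C1=C7, C3=C4 with TBS-oxy on C3, TBS-oxy on C6, ethylene ketal at C10, H5 and H6 on the same face | CCOC(=O)C1=C[C@@H](O[Si](C)(C)C(C)(C)C)[C@@H]2C(=C(O[Si](C)(C)C(C)(C)C)C1)CCC23OCCO3 | intermediate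
13 | allylic alcohol: as 12 with CH2OH on C1 | OCC1=C[C@@H](O[Si](C)(C)C(C)(C)C)[C@@H]2C(=C(O[Si](C)(C)C(C)(C)C)C1)CCC23OCCO3 | intermediate
14 | sulfonylhydrazine: N-allylic N-(2-nitrophenylsulfonyl)hydrazine from 13 | NN(CC1=C[C@@H](O[Si](C)(C)C(C)(C)C)[C@@H]2C(=C(O[Si](C)(C)C(C)(C)C)C1)CCC23OCCO3)S(=O)(=O)c1ccccc1[N+](=O)[O-] | intermediate
15 | allylic diazene (C1–CH2–N=NH) | N=NCC1=C[C@@H](O[Si](C)(C)C(C)(C)C)[C@@H]2C(=C(O[Si](C)(C)C(C)(C)C)C1)CCC23OCCO3 | intermediate
16 | exo-methylene silyl enol ether: C1=CH2, C7H2, C3=C4 silyl enol ether, C6–OTBS, C10 ketal | C=C1C[C@@H](O[Si](C)(C)C(C)(C)C)[C@@H]2C(=C(O[Si](C)(C)C(C)(C)C)C1)CCC23OCCO3 | intermediate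
17 | methyl ketone: C4–CH3 cis to H5, C3 ketone, C1=CH2 | C=C1C[C@@H](O[Si](C)(C)C(C)(C)C)[C@@H]2[C@](C)(C(=O)C1)CCC23OCCO3 | intermediate
18 | enone ketal: C1(CH3)=C2–C3=O, cis-fused, C6–OTBS, C10 ketal | CC1=CC(=O)[C@]2(C)CCC3(OCCO3)[C@@H]2[C@H](O[Si](C)(C)C(C)(C)C)C1 | intermediate
19 | enone ketone: as 18 with C10 ketone | CC1=CC(=O)[C@]2(C)CCC(=O)[C@@H]2[C@H](O[Si](C)(C)C(C)(C)C)C1 | intermediate
20 | lithium enolate (C9=C10–OLi) | CC1=CC(=O)[C@]2(C)CC=C(O[Li])[C@@H]2[C@H](O[Si](C)(C)C(C)(C)C)C1 | intermediate
21 | enol triflate (C9=C10–OTf) | CC1=CC(=O)[C@]2(C)CC=C(OS(=O)(=O)C(F)(F)F)[C@@H]2[C@H](O[Si](C)(C)C(C)(C)C)C1 | intermediate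
22 | isopropyl cyclopentene enone (C9=C10–i-Pr) | CC1=CC(=O)[C@]2(C)CC=C(C(C)C)[C@@H]2[C@H](O[Si](C)(C)C(C)(C)C)C1 | intermediate
23 | epoxy enone: C9–C10 epoxide, oxygen cis to H5 and the C4 methyl | CC1=CC(=O)[C@]2(C)C[C@H]3O[C@@]3(C(C)C)[C@@H]2[C@H](O[Si](C)(C)C(C)(C)C)C1 | intermediate
24 | diol: C3–OH trans to the C4 methyl, tertiary C10–OH cis to H5, C6–OTBS | CC1=C[C@H](O)[C@]2(C)CC[C@](O)(C(C)C)[C@@H]2[C@H](O[Si](C)(C)C(C)(C)C)C1 | intermediate
25 | C3 isovalerate of 24 | CC1=C[C@H](OC(=O)CC(C)C)[C@]2(C)CC[C@](O)(C(C)C)[C@@H]2[C@H](O[Si](C)(C)C(C)(C)C)C1 | intermediate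
26 | C6 alcohol | CC1=C[C@H](OC(=O)CC(C)C)[C@]2(C)CC[C@](O)(C(C)C)[C@@H]2[C@H](O)C1 | intermediate
27 | C6 4-acetoxybenzoate | CC1=C[C@H](OC(=O)CC(C)C)[C@]2(C)CC[C@](O)(C(C)C)[C@@H]2[C@H](OC(=O)c2ccc(OC(C)=O)cc2)C1 | intermediate
28 | target: C3 isovalerate, C6 4-hydroxybenzoate, C10 tertiary alcohol, cis-fused | CC1=C[C@H](OC(=O)CC(C)C)[C@]2(C)CC[C@](O)(C(C)C)[C@@H]2[C@H](OC(=O)c2ccc(O)cc2)C1 | target

Total step count: 18.
Longest linear sequence: 16 steps (steps 1–3 and 6–18; steps 4–5 make the second fragment).

Steps most likely to fail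

Step 6. The silyloxy-substituted vinylcarbenoid may react at its vinylogous carbon or give a [3+2] annulation with the silyl enol ether, the diazo compound may electrocyclise to a pyrazole, or face selection by the catalyst may be poor. The fallback carries the C6 oxygen as a C–Si bond and sets out from 5 and 6. Palladium-catalysed coupling of 6 with (E)-(2-iodoethenyl)dimethyl(phenyl)silane (Pd(PPh3)4, Et3N, Bu4NBr, MeCN) gives the silyl-substituted vinyldiazoacetate F1, whose vinyl terminus is not a donor. The same dirhodium-catalysed cyclopropanation/Cope sequence with 5 gives the C6-silyl cycloheptadiene ester F2. DIBAL-H then gives the allylic alcohol F3, the diazene transposition of step 8 gives the exo-methylene compound F4, and TASF/MeI followed by DBU gives the C6-silyl enone ketal F5. Tamao–Fleming oxidation (HBF4·OEt2, then KF, KHCO3, H2O2; retention at C6, the ketal is lost in the acidic stage) gives the hydroxy dione F6, and TBSCl/imidazole brings the route back at 19.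

Step 9. The naked enolate may be O-methylated, may exchange protons and be methylated at C2, or may be attacked on the face that gives the trans-fused ketone. The fallback delivers the methyl carbon as a carbenoid and sets out from 16. Cyclopropanation of the silyl enol ether, the most electron-rich alkene, with Et2Zn/CH2I2 (Simmons–Smith, CH2Cl2, −20 °C) on the face of H5 gives the siloxycyclopropane F7. TBAF (2.2 equiv) removes both silyl groups; the cyclopropanolate opens at the C3–CH2 bond to the C4-methyl ketone and the basic medium conjugates the alkene, giving the hydroxy enone ketal F8. TBSCl/imidazole returns to 18.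

Step 14. Hydride may be delivered to the concave face of the C3 carbonyl (anti to the angular methyl), giving the C3 epimer, or may add in conjugate fashion. The fallback sets the centre by SN2 inversion and sets out from 23. The same reduction then gives the C3-epimeric diol F9, and a Mitsunobu esterification (PPh3, DIAD, 3-methylbutanoic acid, toluene, 0 °C) inverts C3 and installs the isovalerate in one step, returning at 25.

Further compounds
F1 | step 6 | ethyl (3E)-2-diazo-4-[dimethyl(phenyl)silyl]but-3-enoate | CCOC(=O)C(=[N+]=[N-])/C=C/[Si](C)(C)c1ccccc1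
F2 | step 6 | C6-silyl cycloheptadiene ester (as 12 with SiMe2Ph on C6) | CCOC(=O)C1=C[C@@H]([Si](C)(C)c4ccccc4)[C@@H]2C(=C(O[Si](C)(C)C(C)(C)C)C1)CCC23OCCO3
F3 | step 6 | C6-silyl allylic alcohol | OCC1=C[C@@H]([Si](C)(C)c4ccccc4)[C@@H]2C(=C(O[Si](C)(C)C(C)(C)C)C1)CCC23OCCO3
F4 | step 6 | C6-silyl exo-methylene silyl enol ether | C=C1C[C@@H]([Si](C)(C)c4ccccc4)[C@@H]2C(=C(O[Si](C)(C)C(C)(C)C)C1)CCC23OCCO3
F5 | step 6 | C6-silyl enone ketal | CC1=CC(=O)[C@]2(C)CCC3(OCCO3)[C@@H]2[C@H]([Si](C)(C)c3ccccc3)C1
F6 | step 6 | hydroxy dione (C6–OH, C10 ketone, C3 enone) | CC1=CC(=O)[C@]2(C)CCC(=O)[C@@H]2[C@H](O)C1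
F7 | step 9 | siloxycyclopropane (CH2 bridging C3 and C4 on the face of H5) | C=C1C[C@@H](O[Si](C)(C)C(C)(C)C)[C@@H]2[C@@]3(C[C@]3(O[Si](C)(C)C(C)(C)C)C1)CCC24OCCO4
F8 | step 9 | hydroxy enone ketal (as 18 with C6–OH) | CC1=CC(=O)[C@]2(C)CCC3(OCCO3)[C@@H]2[C@H](O)C1
F9 | step 14 | C3-epimeric diol (3-epi-24) | CC1=C[C@@H](O)[C@]2(C)CC[C@](O)(C(C)C)[C@@H]2[C@H](O[Si](C)(C)C(C)(C)C)C1
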